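**Plan**
- Retrosynthesis: the interflavanyl bond C-4–C-6' is cut first (flavan-4-yl cation plus a C-8-blocked gallocatechin). Then O-1–C-2 and C-4a–C-4 of ring C of the upper unit are cut together, giving 3-(benzyloxy)phenol and a (2R,3S)-3-aryl-2,3-epoxy aldehyde.
- Enabling feature: ring A is a resorcinol, so its O-1 and the ortho carbon C-4a form a 1,3-O,C-dinucleophile. C-4, oxygenated C-3 and benzylic C-2 of ring C map onto CHO, C-alpha and C-beta of an epoxy aldehyde, a 1,3-dielectrophile.
- Forward: enal, then epoxy aldehyde, then a titanium-templated [3+3] annulation that closes ring C as a flavan-3,4-diol (epoxide as temporary ring, 4-OH as activating oxidation level). Friedel–Crafts union with 8-bromo-penta-O-benzylgallocatechin at C-6' follows, and one hydrogenolysis removes the benzyl ethers and the bromine block.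
- Stereochemistry: C-3 and C-2 come from the catalytic asymmetric epoxidation (C-2 by inversion on ring closure). C-4 comes from attack anti to 3-OH on the 2,3-trans flavan-4-yl cation. C-2' and C-3' come from (+)-gallocatechin.

Key step: step 5

Assumption: the C-4 configuration of diol 10 is immaterial because C-4 is ionised in step 6, so 10 is carried on as its C-4 epimer mixture.

**Step 1**
Reactants: 1 (+)-gallocatechin
Product: 2 (2R,3S)-5,7-bis(benzyloxy)-2-[3,4,5-tris(benzyloxy)phenyl]chroman-3-ol
Conditions: BnBr (5.2 equiv), K2CO3, DMF, Ar, −10 °C → rt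
Reagents that add atoms: benzyl bromide, BrCc1ccccc1
Why: Williamson etherification of the five phenols, which are far more acidic than the secondary 3-OH, under cold oxygen-free conditions chosen to limit C-benzylation and oxidation of the pyrogallol ring; no stereocentre is touched.

**Step 2**
Reactants: 2 penta-O-benzylgallocatechin
Product: 3 (2R,3S)-5,7-bis(benzyloxy)-8-bromo-2-[3,4,5-tris(benzyloxy)phenyl]chroman-3-ol
Conditions: NBS (1.0 equiv), CH2Cl2, −78 °C → rt
Reagents that add atoms: N-bromosuccinimide, O=C1CCC(=O)N1Br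
Why: Electrophilic aromatic bromination should go to C-8, the most activated and accessible position of ring A in 5,7-di-O-benzyl flavan-3-ols, so that bromine blocks C-8 and leaves C-6 as the only nucleophilic site for step 6.

**Step 3**
Reactants: 4 3,4-bis(benzyloxy)benzaldehyde
Product: 5 (E)-3-[3,4-bis(benzyloxy)phenyl]prop-2-enal
Conditions: Ph3P=CHCHO (1.05 equiv), toluene, 90 °C
Reagents that add atoms: (triphenylphosphoranylidene)acetaldehyde, O=CC=P(c1ccccc1)(c1ccccc1)c1ccccc1
Why: Wittig olefination with a stabilised formyl ylide should give the E-enal under thermodynamic control.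

**Step 4**
Reactants: 5 (E)-enal
Product: 6 (2R,3S)-3-[3,4-bis(benzyloxy)phenyl]oxirane-2-carbaldehyde
Conditions: 35% aq. H2O2 (1.3 equiv), (R)-2-{bis[3,5-bis(trifluoromethyl)phenyl](trimethylsilyloxy)methyl}pyrrolidine (10 mol%), CH2Cl2, rt
Reagents that add atoms: hydrogen peroxide, OO
Why: Iminium–enamine organocatalytic epoxidation, in which hydroperoxide adds to the beta carbon of the E-iminium on the face away from the diaryl(silyloxy)methyl group and the enamine then closes onto the O–O bond to give the trans epoxide; the (R)-catalyst is chosen on this shielding model to deliver the (2R,3S) isomer.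

**Step 5**
Reactants: 7 3-(benzyloxy)phenol; 6 (2R,3S)-epoxy aldehyde
Product: 10 (2R,3S)-7-(benzyloxy)-2-[3,4-bis(benzyloxy)phenyl]chromane-3,4-diol (C-4 epimers), via aryloxytitanium triisopropoxide 8 (not isolated), via epoxy carbinol adduct 9 (not isolated)
Conditions: 7, Ti(OiPr)4 (1.05 equiv), toluene, rt, i-PrOH removed under vacuum; then 6, toluene, 0 °C → 40 °C; aq. NaHCO3
Reagents that add atoms: titanium tetraisopropoxide, CC(C)O[Ti](OC(C)C)(OC(C)C)OC(C)C (its atoms remain only in intermediate 8)
Why: Proposed new method: aryloxytitanium 8 binds the aldehyde of 6 and delivers it through a six-membered transition state to the ortho carbon para to the benzyloxy group (bond C-4a–C-4); the titanium 2,3-epoxy alkoxide 9 so formed is then opened at its benzylic carbon by the phenol oxygen (bond O-1–C-2), a formal [3+3] annulation. The closest known reaction types are the ortho-specific hydroxyalkylation of titanium and magnesium phenoxides with alpha-alkoxy aldehydes, the Ti(OiPr)4-mediated C-3-selective opening of 2,3-epoxy alcohols, and the acid-mediated epoxy-phenol cyclisation used for 2,3-trans-flavan-3-ols; their merger in one flask on an epoxy aldehyde is the new element. Ring C closes by a 6-endo-tet epoxide opening, which should be favoured over 5-exo closure to a dihydrobenzofuran by the cation-stabilising 3,4-bis(benzyloxy)phenyl group and by chelation of the C-4 alkoxide and the epoxide oxygen to titanium, which activates the distal carbon. C-2 is set as R by anti (invertive) attack on the (S)-configured benzylic epoxide carbon, C-3 keeps its C–O bond and so the configuration from step 4, and C-4 forms without control, which is harmless because it is ionised in step 6. The step needs ortho-C attack over O- and para-alkylation, which the titanium chelate should provide, and attack at C-6 over C-2 of the phenol, which the crowding of C-2 between two oxygen substituents should secure.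

**Step 6**
Reactants: 10 flavan-3,4-diol; 3 8-bromo-penta-O-benzylgallocatechin
Product: 11 (2R,3S,4S)-7-(benzyloxy)-2-[3,4-bis(benzyloxy)phenyl]-4-{(2R,3S)-5,7-bis(benzyloxy)-8-bromo-3-hydroxy-2-[3,4,5-tris(benzyloxy)phenyl]chroman-6-yl}chroman-3-ol
Conditions: 3 (3 equiv), TiCl4 (1.1 equiv), CH2Cl2–THF 9:1, 0 °C → rt; aq. NaHCO3
Reagents that add atoms: none
Why: Friedel–Crafts alkylation of the flavan-3,4-diol/flavan-3-ol type: TiCl4 ionises the 4-OH to the 7-benzyloxy-stabilised flavan-4-yl cation, and C-6 of 3 (C-8 being blocked) should attack anti to the quasi-equatorial 3-OH of the 2,3-trans half-chair, setting C-4 as S (3,4-trans).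

**Step 7**
Reactants: 11 protected bromo dimer
Product: 12 target
Conditions: H2 (1 atm), Pd(OH)2/C, Et3N, THF–MeOH–H2O, rt
Reagents that add atoms: none
Why: Catalytic hydrogenolysis should cleave the eight benzyl ethers and, with Et3N as acid scavenger, the aryl C–Br bond in one operation without touching any stereocentre.

**Compound list**
1 | (+)-gallocatechin, (2R,3S)-2-(3,4,5-trihydroxyphenyl)chromane-3,5,7-triol | O[C@H]1Cc2c(O)cc(O)cc2O[C@@H]1c1cc(O)c(O)c(O)c1 | starting material
2 | (2R,3S)-5,7-bis(benzyloxy)-2-[3,4,5-tris(benzyloxy)phenyl]chroman-3-ol | O[C@H]1Cc2c(OCc3ccccc3)cc(OCc3ccccc3)cc2O[C@@H]1c1cc(OCc2ccccc2)c(OCc2ccccc2)c(OCc2ccccc2)c1 | intermediate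
3 | (2R,3S)-5,7-bis(benzyloxy)-8-bromo-2-[3,4,5-tris(benzyloxy)phenyl]chroman-3-ol | O[C@H]1Cc2c(OCc3ccccc3)cc(OCc3ccccc3)c(Br)c2O[C@@H]1c1cc(OCc2ccccc2)c(OCc2ccccc2)c(OCc2ccccc2)c1 | intermediate
4 | 3,4-bis(benzyloxy)benzaldehyde | O=Cc1ccc(OCc2ccccc2)c(OCc2ccccc2)c1 | starting material
5 | (E)-3-[3,4-bis(benzyloxy)phenyl]prop-2-enal | O=C/C=C/c1ccc(OCc2ccccc2)c(OCc2ccccc2)c1 | intermediate
6 | (2R,3S)-3-[3,4-bis(benzyloxy)phenyl]oxirane-2-carbaldehyde (trans) | O=C[C@@H]1O[C@H]1c1ccc(OCc2ccccc2)c(OCc2ccccc2)c1 | intermediate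
7 | 3-(benzyloxy)phenol | Oc1cccc(OCc2ccccc2)c1 | starting material
8 | [3-(benzyloxy)phenoxy]titanium triisopropoxide | CC(C)O[Ti](OC(C)C)(OC(C)C)Oc1cccc(OCc2ccccc2)c1 | intermediate
9 | 5-(benzyloxy)-2-{[(2S,3S)-3-[3,4-bis(benzyloxy)phenyl]oxiran-2-yl](hydroxy)methyl}phenol, carbinol epimers, titanium-bound in the flask and drawn metal-free | Oc1cc(OCc2ccccc2)ccc1C(O)[C@@H]1O[C@H]1c1ccc(OCc2ccccc2)c(OCc2ccccc2)c1 | intermediate
10 | (2R,3S)-7-(benzyloxy)-2-[3,4-bis(benzyloxy)phenyl]chromane-3,4-diol, C-4 epimers | O[C@H]1C(O)c2ccc(OCc3ccccc3)cc2O[C@@H]1c1ccc(OCc2ccccc2)c(OCc2ccccc2)c1 | intermediate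
11 | (2R,3S,4S)-7-(benzyloxy)-2-[3,4-bis(benzyloxy)phenyl]-4-{(2R,3S)-5,7-bis(benzyloxy)-8-bromo-3-hydroxy-2-[3,4,5-tris(benzyloxy)phenyl]chroman-6-yl}chroman-3-ol | c1ccccc1COc1ccc2c(c1)O[C@H](c1ccc(OCc3ccccc3)c(OCc3ccccc3)c1)[C@@H](O)[C@@H]2c1c(OCc3ccccc3)c(Br)c2c(c1OCc1ccccc1)C[C@H](O)[C@@H](c1cc(OCc3ccccc3)c(OCc3ccccc3)c(OCc3ccccc3)c1)O2 | intermediate
12 | target | Oc1ccc2c(c1)O[C@H](c1ccc(O)c(O)c1)[C@@H](O)[C@@H]2c1c(O)cc2c(c1O)C[C@H](O)[C@@H](c1cc(O)c(O)c(O)c1)O2 | target

**Step count and risks**
Total steps: 7. Longest linear sequence: 5 (steps 3 to 7, from 4 to 12).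

Steps most likely to fail:

1. Step 5 (Proposed new method). What may go wrong: O- or para-alkylation instead of ortho-C attack, isopropoxide transfer to the aldehyde or epoxide, 5-exo closure, Payne-type epoxide migration, or ionisation of the product at C-4 and capture by a second phenoxide. The fallback uses known chemistry, sets out from 6 (with 7 as aryl source) and returns at 10. Phenol 7 is brominated ortho to the hydroxyl (Br2, t-BuNH2, toluene, −70 °C) to give 5-(benzyloxy)-2-bromophenol F1. F1 is treated with n-BuLi (2.1 equiv, THF, −78 °C) to give lithium 5-(benzyloxy)-2-lithiophenolate F2. F2 adds to the aldehyde of 6 and, after NH4Cl, gives the metal-free epoxy carbinol 9. PPTS in CH2Cl2 at 0 °C then closes ring C by the acid-mediated 6-endo epoxide opening to give 10.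

2. Step 6. What may go wrong: slow attack by the hindered, bromine-deactivated C-6 so that the cation is consumed by self-condensation with ring A of 10, or erosion of the anti facial selectivity at C-4. The fallback is a protecting-group-free biomimetic condensation that sets out from 10 (and 1) and returns at 12. Diol 10 is debenzylated under neutral conditions (H2, Pd/C, EtOAc–MeOH, rt) to (2R,3S)-2-(3,4-dihydroxyphenyl)chromane-3,4,7-triol F3. F3 is condensed with an excess of 1 in 0.1 M aq. HCl at rt. The 4,6-linked dimer 12, expected to be the minor regioisomer beside the 4,8-linked one, is separated on Sephadex LH-20.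

3. Step 4. What may go wrong: slow hydroperoxide addition to the electron-rich iminium, low enantioselectivity, or opening of the electron-rich benzylic epoxide during reaction or isolation. The fallback sets out from 5 and returns at 6. Enal 5 is reduced (NaBH4, CeCl3·7H2O, MeOH, 0 °C) to (E)-3-[3,4-bis(benzyloxy)phenyl]prop-2-en-1-ol F4. Sharpless asymmetric epoxidation (Ti(OiPr)4, L-(+)-diethyl tartrate, t-BuOOH, 4 Å MS, CH2Cl2, −20 °C) gives [(2S,3S)-3-[3,4-bis(benzyloxy)phenyl]oxiran-2-yl]methanol F5. Dess–Martin oxidation (NaHCO3, CH2Cl2, 0 °C) then gives 6.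

**Further compounds**
F1 | step 5 | 5-(benzyloxy)-2-bromophenol | Oc1cc(OCc2ccccc2)ccc1Br
F2 | step 5 | lithium 5-(benzyloxy)-2-lithiophenolate | [Li]Oc1cc(OCc2ccccc2)ccc1[Li]
F3 | step 6 | (2R,3S)-2-(3,4-dihydroxyphenyl)chromane-3,4,7-triol, C-4 epimers | O[C@H]1C(O)c2ccc(O)cc2O[C@@H]1c1ccc(O)c(O)c1
F4 | step 4 | (E)-3-[3,4-bis(benzyloxy)phenyl]prop-2-en-1-ol | OC/C=C/c1ccc(OCc2ccccc2)c(OCc2ccccc2)c1
F5 | step 4 | [(2S,3S)-3-[3,4-bis(benzyloxy)phenyl]oxiran-2-yl]methanol | OC[C@@H]1O[C@H]1c1ccc(OCc2ccccc2)c(OCc2ccccc2)c1
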